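**Plan**

Cuts: C4–OH back to C4=O. Then C3–C4 and O–C2 together (retro-(3+2), isoxazoline 39). Then O7–C19 (lactone), C8–C17 (aldol), C7–C8 (furyllithium + Weinreb amide), C9–C10 (Ireland–Claisen), and C1–C15 and C1–C2 (alkylation of carvone).
Enabling feature: in the ten-membered ring, the syn-1,3-dioxygenated triad C2(OAc)–C3H2–C4(OH) lies between quaternary C1 and the Z C5=C6 bond. This is the retron of a Δ2-isoxazoline made from a C4 nitrile oxide (conjugated to C5=C6) and a C2=C3 vinyl group on C1.
Ring order: cyclohexene (from (S)-carvone), then the γ-lactone (steps 16–17, via a furan and a temporary pyran ring O8–C4), then the ten-membered ring last (step 22).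
Stereochemistry: C14 comes from carvone (Criegee, retention). C1 is set by methylation anti to the isopropenyl group. A temporary β C12–O bond (epoxidation anti to C14–O, then Wharton) is relayed to C10 and C9 in the Claisen step. C8/C17 come from a Felkin-type aldol, C7 from axial hydride delivery, C2 from the cycloaddition and C4 from CBS reduction.
Helpers and their removal: the pyran ring locks Z-C5=C6 and masks the C4 aldehyde (opened in step 20). O8-TMS is removed in step 25 and the isoxazoline nitrogen in step 23. Keeping C4 as C=N or C=O to the end sets its free OH apart from the four acetates.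

Key step: step 22

Remark: briarane numbering is used for every intermediate, and β is the face of the C15 methyl group. The hydroperoxide carbon in 5/6 and the lactol carbon C4 in 28–33 are epimer mixtures of no consequence. Compounds 13 and 20 are taken as purchasable.

**Step 1**
Reactants: 1 (S)-(+)-carvone
Product: 2 hydroxymethylene ketone (C2 attached to C1 as the Z enol)
Conditions: NaH, HCO2Et, THF, 0 °C to rt; 1 M HCl work-up
Reagents that add atoms: ethyl formate, CCOC=O
Why: Claisen-type formylation of the only enolisable α'-methylene group (C1) brings in C2 as a stable hydroxymethylene ketone, and no stereocentre is formed.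

**Step 2**
Reactants: 2 hydroxymethylene ketone
Product: 3 keto aldehyde (C1 quaternary: CH3 β and CHO α; C14 isopropenyl α)
Conditions: MeI, K2CO3, acetone, rt
Reagents that add atoms: iodomethane, CI
Why: C-alkylation of the β-keto aldehyde enolate sets quaternary C1, because allylic strain turns the neighbouring C14 isopropenyl group axial and methyl iodide should enter from the opposite (β) face.

**Step 3**
Reactants: 3 keto aldehyde
Product: 4 vinyl ketone (C2=C3 vinyl α on C1)
Conditions: Ph3PCH3Br, KOtBu, THF, 0 °C; then 3, –78 to 0 °C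
Reagents that add atoms: methyltriphenylphosphonium bromide, C[P+](c1ccccc1)(c1ccccc1)c1ccccc1.[Br-]
Why: Wittig methylenation is chemoselective because the aldehyde reacts far faster than the doubly flanked conjugated C10 ketone, and non-enolisable C1 cannot epimerise.

**Step 4**
Reactants: 4 vinyl ketone
Product: 7 C14 acetate enone, via methoxy hydroperoxide 5 (not isolated), via peracetate 6 (not isolated)
Conditions: O3 (1 equiv, Sudan III end point), CH2Cl2–MeOH, –78 °C; concentrate; Ac2O, Et3N, cat. DMAP, CH2Cl2, 0 to 40 °C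
Reagents that add atoms: ozone, [O-][O+]=O; methanol, CO
Why: Ozonolysis in methanol followed by Criegee rearrangement of the peracetate should attack the electron-rich 1,1-disubstituted isopropenyl bond before the neopentyl vinyl group and the enone, and C14 migrates from carbon to oxygen with retention, the acetyl carbons of 7 being the old isopropenyl carbon pair.

**Step 5**
Reactants: 7 C14 acetate enone
Product: 8 C14 hydroxy enone
Conditions: cat. K2CO3, MeOH, 0 °C
Reagents that add atoms: none
Why: Base-catalysed transesterification frees the C14 alcohol under conditions too mild for retro-aldol cleavage, since an acetate would not survive the enolate and organolithium steps ahead.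

**Step 6**
Reactants: 8 C14 hydroxy enone
Product: 9 C14 TBS ether enone
Conditions: TBSCl, imidazole, DMF, rt
Reagents that add atoms: tert-butyldimethylsilyl chloride, CC(C)(C)[Si](C)(C)Cl
Why: Standard silylation of the secondary alcohol gives a base-stable ether.

**Step 7**
Reactants: 9 C14 TBS ether enone
Product: 10 β-11,12-epoxy ketone
Conditions: 30% H2O2, cat. NaOH, MeOH, 0 °C
Reagents that add atoms: hydrogen peroxide, OO
Why: Weitz–Scheffer nucleophilic epoxidation touches only the enone, and hydroperoxide should add axially to C12 trans to the C14 substituent, as with carvone, placing the epoxide on the β face.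

**Step 8**
Reactants: 10 β-11,12-epoxy ketone
Product: 12 C12 β-allylic alcohol (C10=C11), via epoxy hydrazone 11 (not isolated)
Conditions: N2H4·H2O, cat. AcOH, MeOH, 0 °C to rt, under argon
Reagents that add atoms: none
Why: Wharton transposition (hydrazone formation, epoxide opening, loss of N2) leaves the β C12–O bond untouched and moves the double bond to C10=C11, while exclusion of air avoids diimide reduction of the vinyl group.

**Step 9**
Reactants: 12 C12 β-allylic alcohol; 13 (tert-butyldimethylsilyloxy)acetic acid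
Product: 14 C12 glycolate ester
Conditions: DCC, cat. DMAP, CH2Cl2, 0 °C to rt
Reagents that add atoms: none
Why: Steglich esterification joins the glycolate unit (C8, C9) to the C12 alcohol with retention at C12.

**Step 10**
Reactants: 14 C12 glycolate ester
Product: 17 C8 carboxylic acid (C9 OTBS; C9 β on C10; C11=C12), via silyl ketene acetal 15 (not isolated), via trimethylsilyl ester 16 (not isolated)
Conditions: LDA, THF, –78 °C; TMSCl; to rt then 50 °C; 1 M HCl work-up
Reagents that add atoms: none
Why: In the Ireland–Claisen rearrangement the [3,3] shift is suprafacial, so the β C12–O bond is traded for a β C10–C9 bond (H-10 α) and the alkene returns to C11=C12, and the boat-like transition state usual for cyclohexenyl esters, which keeps the C9 silyloxy group of the chelated Z-enolate away from quaternary C1, should set C9.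

**Step 11**
Reactants: 17 C8 carboxylic acid
Product: 19 C8 Weinreb amide, via acyl imidazole 18 (not isolated)
Conditions: CDI, CH2Cl2, rt; then MeNH(OMe)·HCl
Reagents that add atoms: N,O-dimethylhydroxylamine hydrochloride, CNOC.Cl
Why: Amide coupling through the acyl imidazole gives the Weinreb amide without touching C9.

**Step 12**
Reactants: 20 5-bromofuran-3-carboxylic acid
Product: 21 (5-bromofuran-3-yl)methanol
Conditions: BH3·THF, THF, 0 °C to rt; aqueous work-up
Reagents that add atoms: none
Why: Borane reduces the carboxylic acid chemoselectively and leaves the bromofuran intact.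

**Step 13**
Reactants: 21 (5-bromofuran-3-yl)methanol
Product: 22 2-bromo-4-(TBS-oxymethyl)furan
Conditions: TBSCl, imidazole, DMF, rt
Reagents that add atoms: tert-butyldimethylsilyl chloride, CC(C)(C)[Si](C)(C)Cl
Why: Standard silylation protects the future C16 alcohol.

**Step 14**
Reactants: 19 C8 Weinreb amide; 22 2-bromo-4-(TBS-oxymethyl)furan
Product: 24 furyl ketone (furan = C4 to C7 plus C16), via furyllithium 23 (not isolated)
Conditions: 22, n-BuLi, THF, –78 °C; then 19, –78 to –20 °C; AcOH quench
Reagents that add atoms: none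
Why: Bromine–lithium exchange and Weinreb ketone synthesis form C7–C8, the chelated tetrahedral intermediate stopping over-addition and the low temperature keeping C9 intact.

**Step 15**
Reactants: 24 furyl ketone; 25 methyl propanoate
Product: 27 tertiary C8 carbinol ester, via lithium enolate 26 (not isolated)
Conditions: 25, LDA, THF–DMPU, –78 °C; anhydrous CeCl3; then 24, –78 °C; AcOH quench
Reagents that add atoms: none
Why: Aldol addition of the propionate Z(O)-enolate to the ketone forms C8–C17, the non-chelating C9 silyl ether directing attack in the polar Felkin–Anh (Cornforth) sense to give 8R, a closed transition state with the bulky C9 branch equatorial giving the 8,17-syn (17R) relation, and cerium lowering the basicity.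

**Step 16**
Reactants: 27 tertiary C8 carbinol ester
Product: 28 pyranone lactol (ring O8–C8–C7(=O)–C6=C5–C4(OH))
Conditions: NBS, NaHCO3, THF–H2O, 0 °C
Reagents that add atoms: water, O
Why: In the Achmatowicz rearrangement the electron-rich furan is oxidised faster than the isolated alkenes, and the C8 hydroxyl captures the Z-enedione as a pyranone lactol, a temporary ring that locks the Z C5=C6 geometry, masks the C4 aldehyde and ties up O8.

**Step 17**
Reactants: 28 pyranone lactol
Product: 30 bicyclic lactone lactol (γ-lactone cis-fused to the pyran), via hydroxy ester 29 (not isolated)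
Conditions: NaBH4, CeCl3·7H2O, MeOH, –78 to 0 °C
Reagents that add atoms: none
Why: In the Luche 1,2-reduction hydride should enter axially and anti to the pseudo-axial CH(CH3)CO2CH3 branch on C8, so O7 ends cis to that branch (7S) and closes the γ-lactone by spontaneous transesterification.

**Step 18**
Reactants: 30 bicyclic lactone lactol
Product: 31 triol lactol
Conditions: HF·pyridine, pyridine–THF, 0 °C to rt
Reagents that add atoms: none
Why: Fluoride-mediated desilylation removes all three TBS ethers now that no strongly basic step remains, and lactone and lactol tolerate buffered HF.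

**Step 19**
Reactants: 31 triol lactol
Product: 32 tetraacetate (C9 C14 C16 acetates plus anomeric C4 acetate)
Conditions: Ac2O, pyridine, cat. DMAP, CH2Cl2, rt
Reagents that add atoms: acetic anhydride, CC(=O)OC(C)=O
Why: Exhaustive acetylation installs the final C9, C14 and C16 acetates and a labile anomeric one, while O8 is protected as the ring oxygen.

**Step 20**
Reactants: 32 tetraacetate
Product: 34 (E)-enal (E)-oxime with free C8 hydroxyl, via lactol triacetate 33 (not isolated)
Conditions: NH2OH·HCl (2.2 equiv), pyridine, EtOH, 0 °C to rt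
Reagents that add atoms: hydroxylamine hydrochloride, NO.Cl
Why: Hydroxylamine first removes the activated anomeric acetate by acyl transfer and then condenses with the open hydroxy-enal form of the lactol (oxime formation), which opens the temporary pyran ring with the C5=C6 geometry kept.

**Step 21**
Reactants: 34 (E)-enal (E)-oxime
Product: 36 O8-trimethylsilyl oxime, via bis-silyl derivative 35 (not isolated)
Conditions: TMSOTf, 2,6-lutidine, CH2Cl2, –78 to 0 °C; then MeOH, 0 °C
Reagents that add atoms: trimethylsilyl triflate, C[Si](C)(C)OS(=O)(=O)C(F)(F)F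
Why: Silylation of the hindered tertiary C8 hydroxyl with the triflate, followed by methanolysis of the far more labile oxime O-silyl group, blocks the hydroxyl that would otherwise trap the nitrile oxide.

**Step 22**
Reactants: 36 O8-trimethylsilyl oxime
Product: 39 2,4-bridged isoxazoline (ten-membered ring closed), via hydroximoyl chloride 37 (not isolated), via nitrile oxide 38 (not isolated)
Conditions: NCS, DMF, rt; then syringe-pump addition to Et3N, toluene, 80 °C (final 1 mM)
Reagents that add atoms: none
Why: Proposed new method: NCS chlorination of the aldoxime and 1,3-elimination of HCl release the conjugated nitrile oxide 38, whose C4–N–O dipole should add in one concerted, suprafacial (3+2) event to the C2=C3 vinyl group on C1, making C3–C4 and O–C2 together. The closest known reaction type is the intramolecular nitrile oxide–olefin cycloaddition that closes large rings as 3,5-bridged isoxazolines, and a ten-membered carbocycle has not been closed in this mode, hence the label. The isoxazoline closes by the (3+2) process itself and the ten-membered carbocycle closes in the bridged mode (dipole carbon to the terminal CH2, oxygen to the substituted carbon), giving a bicyclo[7.2.1] frame whose C4=N bond is E within an eleven-membered circuit and so breaks no bridgehead rule. C2 is the only new stereocentre: the tether leaves C10 on the β face, gauche to the α-vinyl group, so C3 has to lie next to C10 and the dipole oxygen has to pass on the open side next to C15, which is attack on the Si face of C2 and should give 2S. The regiochemistry is the innate one of monosubstituted alkenes, the trisubstituted C11=C12 and conjugated C5=C6 bonds are much poorer dipolarophiles, the O8 silyl ether blocks six-ring addition of the C8 hydroxyl to the dipole, and slow release at high dilution holds back furoxan formation. Closure is helped because only the C10–C9, C9–C8 and C7–C6 bonds and the vinyl rotor are free, the E C5=C6 bond, the lactone, the cyclohexene and the quaternary C1 and C8 fixing the rest.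

**Step 23**
Reactants: 39 2,4-bridged isoxazoline
Product: 41 C2 hydroxy C4 enone, via hydroxy imine 40 (not isolated)
Conditions: Mo(CO)6, MeCN–H2O, 80 °C
Reagents that add atoms: water, O
Why: Molybdenum hexacarbonyl cleaves the N–O bond reductively and the conjugated imine hydrolyses, which removes the helper nitrogen and unveils the aldol-type C2 hydroxyl and C4 enone without touching alkenes, esters or C2.

**Step 24**
Reactants: 41 C2 hydroxy C4 enone
Product: 42 C2 acetoxy C4 enone
Conditions: Ac2O, pyridine, cat. DMAP, CH2Cl2, 0 °C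
Reagents that add atoms: acetic anhydride, CC(=O)OC(C)=O
Why: Mild acetylation of the C2 alcohol completes the acetate set while C4 is still a ketone, which is how the free C4 hydroxyl of the target is told apart from the four acetates, and the low temperature avoids β-elimination.

**Step 25**
Reactants: 42 C2 acetoxy C4 enone
Product: 44 CNP0226727.2 (target), via O8-silyl ether 43 (not isolated)
Conditions: (S)-Me-CBS (30 mol %), catecholborane, toluene, –78 °C; then MeOH, 0.5 M HCl, THF, 0 °C
Reagents that add atoms: none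
Why: In the Corey–Bakshi–Shibata reduction, with the alkenyl side (C5) as the large and C3H2 as the small group, the (S)-oxazaborolidine should deliver hydride to give 4R under reagent control, and the acidic work-up removes the O8 silyl helper.

**Compound list**

1 | (S)-(+)-carvone | O=C1C(C)=CC[C@H](C(C)=C)C1 | starting material
2 | hydroxymethylene ketone | O=C1C(C)=CC[C@H](C(C)=C)/C1=C/O | intermediate
3 | keto aldehyde (C1: CH3 β, CHO α) | O=C1C(C)=CC[C@H](C(C)=C)[C@]1(C)C=O | intermediate
4 | vinyl ketone | O=C1C(C)=CC[C@H](C(C)=C)[C@]1(C)C=C | intermediate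
5 | methoxy hydroperoxide | O=C1C(C)=CC[C@H](C(C)(OC)OO)[C@]1(C)C=C | intermediate
6 | peracetate | O=C1C(C)=CC[C@H](C(C)(OC)OOC(C)=O)[C@]1(C)C=C | intermediate
7 | C14 acetate enone | O=C1C(C)=CC[C@H](OC(C)=O)[C@]1(C)C=C | intermediate
8 | C14 hydroxy enone | O=C1C(C)=CC[C@H](O)[C@]1(C)C=C | intermediate
9 | C14 TBS ether enone | O=C1C(C)=CC[C@H](O[Si](C)(C)C(C)(C)C)[C@]1(C)C=C | intermediate
10 | β-11,12-epoxy ketone | O=C1[C@@]2(C)O[C@H]2C[C@H](O[Si](C)(C)C(C)(C)C)[C@]1(C)C=C | intermediate
11 | epoxy hydrazone | NN=C1[C@@]2(C)O[C@H]2C[C@H](O[Si](C)(C)C(C)(C)C)[C@]1(C)C=C | intermediate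
12 | C12 β-allylic alcohol | O[C@H]1C[C@H](O[Si](C)(C)C(C)(C)C)[C@](C)(C=C)C=C1C | intermediate
13 | (tert-butyldimethylsilyloxy)acetic acid | OC(=O)CO[Si](C)(C)C(C)(C)C | starting material
14 | C12 glycolate ester | O=C(CO[Si](C)(C)C(C)(C)C)O[C@H]1C[C@H](O[Si](C)(C)C(C)(C)C)[C@](C)(C=C)C=C1C | intermediate
15 | silyl ketene acetal | C[Si](C)(C)O/C(=C\O[Si](C)(C)C(C)(C)C)O[C@H]1C[C@H](O[Si](C)(C)C(C)(C)C)[C@](C)(C=C)C=C1C | intermediate
16 | trimethylsilyl ester | C[Si](C)(C)OC(=O)[C@@H](O[Si](C)(C)C(C)(C)C)[C@H]1C(C)=CC[C@H](O[Si](C)(C)C(C)(C)C)[C@]1(C)C=C | intermediate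
17 | C8 carboxylic acid | OC(=O)[C@@H](O[Si](C)(C)C(C)(C)C)[C@H]1C(C)=CC[C@H](O[Si](C)(C)C(C)(C)C)[C@]1(C)C=C | intermediate
18 | acyl imidazole | O=C(n1ccnc1)[C@@H](O[Si](C)(C)C(C)(C)C)[C@H]1C(C)=CC[C@H](O[Si](C)(C)C(C)(C)C)[C@]1(C)C=C | intermediate
19 | C8 Weinreb amide | CON(C)C(=O)[C@@H](O[Si](C)(C)C(C)(C)C)[C@H]1C(C)=CC[C@H](O[Si](C)(C)C(C)(C)C)[C@]1(C)C=C | intermediate
20 | 5-bromofuran-3-carboxylic acid | OC(=O)c1coc(Br)c1 | starting material
21 | (5-bromofuran-3-yl)methanol | OCc1coc(Br)c1 | intermediate
22 | 2-bromo-4-(TBS-oxymethyl)furan | CC(C)(C)[Si](C)(C)OCc1coc(Br)c1 | intermediate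
23 | furyllithium | CC(C)(C)[Si](C)(C)OCc1coc([Li])c1 | intermediate
24 | furyl ketone | O=C(c1cc(CO[Si](C)(C)C(C)(C)C)co1)[C@@H](O[Si](C)(C)C(C)(C)C)[C@H]1C(C)=CC[C@H](O[Si](C)(C)C(C)(C)C)[C@]1(C)C=C | intermediate
25 | methyl propanoate | CCC(=O)OC | starting material
26 | lithium Z(O)-enolate of 25 | C/C=C(\[O-])OC.[Li+] | intermediate
27 | tertiary C8 carbinol ester | COC(=O)[C@H](C)[C@@](c1cc(CO[Si](C)(C)C(C)(C)C)co1)(O)[C@@H](O[Si](C)(C)C(C)(C)C)[C@H]1C(C)=CC[C@H](O[Si](C)(C)C(C)(C)C)[C@]1(C)C=C | intermediate
28 | pyranone lactol | COC(=O)[C@H](C)[C@@]2(OC(O)C(CO[Si](C)(C)C(C)(C)C)=CC2=O)[C@@H](O[Si](C)(C)C(C)(C)C)[C@H]1C(C)=CC[C@H](O[Si](C)(C)C(C)(C)C)[C@]1(C)C=C | intermediate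
29 | hydroxy ester | COC(=O)[C@H](C)[C@@]2(OC(O)C(CO[Si](C)(C)C(C)(C)C)=C[C@@H]2O)[C@@H](O[Si](C)(C)C(C)(C)C)[C@H]1C(C)=CC[C@H](O[Si](C)(C)C(C)(C)C)[C@]1(C)C=C | intermediate
30 | bicyclic lactone lactol | CC(C)(C)[Si](C)(C)OCC1=C[C@@H]2OC(=O)[C@H](C)[C@@]2(OC1O)[C@@H](O[Si](C)(C)C(C)(C)C)[C@H]1C(C)=CC[C@H](O[Si](C)(C)C(C)(C)C)[C@]1(C)C=C | intermediate
31 | triol lactol | OCC1=C[C@@H]2OC(=O)[C@H](C)[C@@]2(OC1O)[C@@H](O)[C@H]1C(C)=CC[C@H](O)[C@]1(C)C=C | intermediate
32 | tetraacetate | CC(=O)OCC1=C[C@@H]2OC(=O)[C@H](C)[C@@]2(OC1OC(C)=O)[C@@H](OC(C)=O)[C@H]1C(C)=CC[C@H](OC(C)=O)[C@]1(C)C=C | intermediate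
33 | lactol triacetate | CC(=O)OCC1=C[C@@H]2OC(=O)[C@H](C)[C@@]2(OC1O)[C@@H](OC(C)=O)[C@H]1C(C)=CC[C@H](OC(C)=O)[C@]1(C)C=C | intermediate
34 | (E)-enal (E)-oxime, free C8 OH | CC(=O)OC/C(/C=N/O)=C/[C@@H]1OC(=O)[C@H](C)[C@@]1(O)[C@@H](OC(C)=O)[C@H]1C(C)=CC[C@H](OC(C)=O)[C@]1(C)C=C | intermediate
35 | bis-silyl derivative | CC(=O)OC/C(/C=N/O[Si](C)(C)C)=C/[C@@H]1OC(=O)[C@H](C)[C@@]1(O[Si](C)(C)C)[C@@H](OC(C)=O)[C@H]1C(C)=CC[C@H](OC(C)=O)[C@]1(C)C=C | intermediate
36 | O8-trimethylsilyl oxime | CC(=O)OC/C(/C=N/O)=C/[C@@H]1OC(=O)[C@H](C)[C@@]1(O[Si](C)(C)C)[C@@H](OC(C)=O)[C@H]1C(C)=CC[C@H](OC(C)=O)[C@]1(C)C=C | intermediate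
37 | hydroximoyl chloride | CC(=O)OC/C(/C(Cl)=N/O)=C/[C@@H]1OC(=O)[C@H](C)[C@@]1(O[Si](C)(C)C)[C@@H](OC(C)=O)[C@H]1C(C)=CC[C@H](OC(C)=O)[C@]1(C)C=C | intermediate
38 | nitrile oxide | CC(=O)OC/C(C#[N+][O-])=C/[C@@H]1OC(=O)[C@H](C)[C@@]1(O[Si](C)(C)C)[C@@H](OC(C)=O)[C@H]1C(C)=CC[C@H](OC(C)=O)[C@]1(C)C=C | intermediate
39 | 2,4-bridged isoxazoline | CC(=O)OC/C1=C/[C@@H]2OC(=O)[C@H](C)[C@@]2(O[Si](C)(C)C)[C@@H](OC(C)=O)[C@H]2C(C)=CC[C@H](OC(C)=O)[C@]2(C)[C@@H]3CC1=NO3 | intermediate
40 | hydroxy imine | CC(=O)OC/C1=C/[C@@H]2OC(=O)[C@H](C)[C@@]2(O[Si](C)(C)C)[C@@H](OC(C)=O)[C@H]2C(C)=CC[C@H](OC(C)=O)[C@]2(C)[C@@H](O)CC1=N | intermediate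
41 | C2 hydroxy C4 enone | CC(=O)OC/C1=C/[C@@H]2OC(=O)[C@H](C)[C@@]2(O[Si](C)(C)C)[C@@H](OC(C)=O)[C@H]2C(C)=CC[C@H](OC(C)=O)[C@]2(C)[C@@H](O)CC1=O | intermediate
42 | C2 acetoxy C4 enone | CC(=O)OC/C1=C/[C@@H]2OC(=O)[C@H](C)[C@@]2(O[Si](C)(C)C)[C@@H](OC(C)=O)[C@H]2C(C)=CC[C@H](OC(C)=O)[C@]2(C)[C@@H](OC(C)=O)CC1=O | intermediate
43 | O8-silyl ether of the target | CC(=O)OC/C1=C/[C@@H]2OC(=O)[C@H](C)[C@@]2(O[Si](C)(C)C)[C@@H](OC(C)=O)[C@H]2C(C)=CC[C@H](OC(C)=O)[C@]2(C)[C@@H](OC(C)=O)C[C@H]1O | intermediate
44 | CNP0226727.2 | CC(=O)OC/C1=C/[C@@H]2OC(=O)[C@H](C)[C@@]2(O)[C@@H](OC(C)=O)[C@H]2C(C)=CC[C@H](OC(C)=O)[C@]2(C)[C@@H](OC(C)=O)C[C@H]1O | target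

Total step count: 25. Longest linear sequence: 23 (steps 1–11 and 14–25).

**Steps most likely to fail**

1. Step 22. Dimerisation or slow decay of the dipole may outrun a strained bridged transition state, or the dipole may add to the other face of the vinyl group. The fallback closes the same C3–C4 bond by polar, known chemistry and without a bridging ring. It sets out from 36. Buffered TiCl3 deoximation gives the (Z)-enal F1. Tsuji–Wacker oxidation of the C1 vinyl group, the only monosubstituted alkene, gives the methyl ketone F2. A boron-mediated intramolecular aldol addition (c-Hex2BCl, Et3N, high dilution) gives the macrocyclic β-hydroxy ketone F3; only C3 can be enolised because C1 is quaternary. Reagent-controlled (R)-Me-CBS/catecholborane reduction of the C2 ketone gives the 2S diol F4. MnO2 then oxidises only the allylic C4 alcohol, and the route is rejoined at 41.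

2. Step 15. Proton transfer from C9–H to the enolate and retro-aldol reversal may stall the addition. Leakage to chelation-type facial attack or to an open transition state may erode control at C8 and C17. The fallback sets out from 24. A Darzens condensation with the enolate of methyl 2-chloropropanoate traps the adduct irreversibly as the glycidic ester F5. SmI2 then cleaves the C17–O bond α to the ester and the samarium enolate is protonated, which returns to 27.

3. Step 8. Hydrazone formation at the C10 carbonyl, which is flanked by two fully substituted carbons, may be too slow, so that hydrazine attacks the epoxide instead. The fallback sets out from 10. NaBH4/CeCl3 reduction gives the epoxy alcohol F6. NaHMDS, CS2 and MeI give the xanthate F7. Bu3SnH/AIBN generates the C10 radical, which opens the epoxide in a Barton–McCombie-type fragmentation, and the route is rejoined at 12.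

**Further compounds**

F1 | step 22 | (Z)-enal with O8-TMS | CC(=O)OC/C(C=O)=C/[C@@H]1OC(=O)[C@H](C)[C@@]1(O[Si](C)(C)C)[C@@H](OC(C)=O)[C@H]1C(C)=CC[C@H](OC(C)=O)[C@]1(C)C=C
F2 | step 22 | C2 methyl ketone enal | CC(=O)OC/C(C=O)=C/[C@@H]1OC(=O)[C@H](C)[C@@]1(O[Si](C)(C)C)[C@@H](OC(C)=O)[C@H]1C(C)=CC[C@H](OC(C)=O)[C@]1(C)C(C)=O
F3 | step 22 | macrocyclic C4 hydroxy C2 ketone (C4 epimers) | CC(=O)OC/C1=C/[C@@H]2OC(=O)[C@H](C)[C@@]2(O[Si](C)(C)C)[C@@H](OC(C)=O)[C@H]2C(C)=CC[C@H](OC(C)=O)[C@]2(C)C(=O)CC1O
F4 | step 22 | 2S 2,4-diol (C4 epimers) | CC(=O)OC/C1=C/[C@@H]2OC(=O)[C@H](C)[C@@]2(O[Si](C)(C)C)[C@@H](OC(C)=O)[C@H]2C(C)=CC[C@H](OC(C)=O)[C@]2(C)[C@@H](O)CC1O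
F5 | step 15 | 8,17-glycidic ester (C17 epimers) | COC(=O)C1(C)O[C@@]1(c2cc(CO[Si](C)(C)C(C)(C)C)co2)[C@@H](O[Si](C)(C)C(C)(C)C)[C@H]1C(C)=CC[C@H](O[Si](C)(C)C(C)(C)C)[C@]1(C)C=C
F6 | step 8 | epoxy alcohol (C10 epimers) | OC1[C@@]2(C)O[C@H]2C[C@H](O[Si](C)(C)C(C)(C)C)[C@]1(C)C=C
F7 | step 8 | C10 S-methyl xanthate | CSC(=S)OC1[C@@]2(C)O[C@H]2C[C@H](O[Si](C)(C)C(C)(C)C)[C@]1(C)C=C
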